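**Plan**
1. Retrosynthesis: remove the three acetates and one benzyl ether, then cut the central CH2–CH2 bond into a primary alkyl radical (half A, free 3-OH) and an α-methylene ketone (half B, 3-OAc). Both halves go back to one β-hydroxy ketone, 15.
2. The cyclohexanone of 15 (C5a–C6–C7–C8–C9–C9a, 1-benzoxepine numbering) is not made six-membered. It comes from a cyclopentanol by a 1,2-shift that inserts C6 between the quaternary C5a and the carbinol carbon (future C7).
3. Enabling feature: the O-bearing ring carbon C7 sits next to C6, the CH that carries the bridge carbon, and C6 is flanked by the quaternary ring-fusion carbon C5a. Written as C7=O with CH2OH on C6, this is the β-hydroxy ketone retron of a semipinacol ring enlargement in which C5a migrates.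
4. Forward order: side chain and C3 on 2-methylcyclopentane-1,3-dione; desymmetrisation (C5a) and inversion (C9a); oxepane by 7-exo alkoxymercuration (trans-5,7 bicycle); vinyl addition, directed epoxidation and ring enlargement to the trans-6,7 bicycle; the two C7 carbinol epimers made separately; radical union; acetylation; debenzylation.
5. Stereochemistry: C3 by ligand control (alkenylation); C5a by catalyst control (CBS); C9a by Mitsunobu inversion; C6 by invertive migration, backed by the equatorial thermodynamic preference; C7 of half A by equatorial methyl addition; C7 of half B by equatorial epoxidation and hydride opening.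

Key step: step 10

Remark (assumption): hydride delivery to 2-alkyl-2-methylcyclopentane-1,3-diones is taken to occur anti to the longer alkyl chain (hydroxyl cis to the chain), which is why the ring carbinol is inverted in step 5; each chiral catalyst is used in the enantiomer that gives the stated configuration.

**Route**

Step 1
Reactants: 1 2-methylcyclopentane-1,3-dione; 2 acrolein
Product: 3 3-(1-methyl-2,5-dioxocyclopentyl)propanal
Conditions: H2O, 25 °C
Reagents that add atoms: none
Why: Michael addition of the acidic 1,3-dione to acrolein is a clean C-alkylation that creates the (still prochiral) quaternary carbon, the future C5a.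

Step 2
Reactants: 3 3-(1-methyl-2,5-dioxocyclopentyl)propanal; 4 2-bromopropene
Product: 6 2-[(3S)-3-hydroxy-4-methylpent-4-en-1-yl]-2-methylcyclopentane-1,3-dione, via trimethylsilyl ether 5 (not isolated)
Conditions: CrCl2 (10 mol %), NiCl2(dme) (2 mol %), chiral oxazoline–sulfonamide ligand (12 mol %), Et3N, Mn, Me3SiCl, LiCl, MeCN, 25 °C; then 1 M HCl, THF, 0 °C
Reagents that add atoms: none
Why: The catalytic asymmetric Nozaki–Hiyama–Kishi alkenylation is aldehyde-selective in the presence of the two ketones, and the chiral chromium–sulfonamide complex controls the face of addition to set (S) at the carbinol carbon (future C3).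

Step 3
Reactants: 6 2-[(3S)-3-hydroxy-4-methylpent-4-en-1-yl]-2-methylcyclopentane-1,3-dione
Product: 7 2-[(3S)-3-(benzyloxy)-4-methylpent-4-en-1-yl]-2-methylcyclopentane-1,3-dione
Conditions: BnOC(=NH)CCl3, TfOH (5 mol %), CH2Cl2–cyclohexane, 0 °C
Reagents that add atoms: benzyl 2,2,2-trichloroacetimidate ClC(Cl)(Cl)C(=N)OCc1ccccc1
Why: Acid-catalysed imidate benzylation avoids base, to which the 2,2-disubstituted 1,3-dione is sensitive (retro-Claisen), and masks the one hydroxyl that is free in the target until the last step.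

Step 4
Reactants: 7 2-[(3S)-3-(benzyloxy)-4-methylpent-4-en-1-yl]-2-methylcyclopentane-1,3-dione
Product: 8 (2R,3R)-2-[(3S)-3-(benzyloxy)-4-methylpent-4-en-1-yl]-3-hydroxy-2-methylcyclopentan-1-one (OH cis to the side chain)
Conditions: (S)-2-methyl-CBS-oxazaborolidine (20 mol %), catecholborane, toluene, −60 °C
Reagents that add atoms: none
Why: Corey–Bakshi–Shibata reduction desymmetrises the diastereotopic carbonyls: the catalyst fixes the carbinol as (R) with the quaternary carbon as the large group, and hydride adds anti to the longer chain, which sets the quaternary carbon as (R).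

Step 5
Reactants: 8 (2R,3R)-2-[(3S)-3-(benzyloxy)-4-methylpent-4-en-1-yl]-3-hydroxy-2-methylcyclopentan-1-one
Product: 9 (1S,2R)-2-[(3S)-3-(benzyloxy)-4-methylpent-4-en-1-yl]-2-methyl-3-oxocyclopentyl 4-nitrobenzoate
Conditions: 4-O2NC6H4CO2H, PPh3, DIAD, toluene, 0 → 25 °C
Reagents that add atoms: 4-nitrobenzoic acid OC(=O)c1ccc(cc1)[N+](=O)[O-]
Why: Mitsunobu inversion with the acidic 4-nitrobenzoic acid, as used for cyclopentanols next to a quaternary carbon such as 17-hydroxy steroids, moves the oxygen to the face of the methyl group, as the trans ring fusion requires.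

Step 6
Reactants: 9 (1S,2R)-2-[(3S)-3-(benzyloxy)-4-methylpent-4-en-1-yl]-2-methyl-3-oxocyclopentyl 4-nitrobenzoate
Product: 10 (2R,3S)-2-[(3S)-3-(benzyloxy)-4-methylpent-4-en-1-yl]-3-hydroxy-2-methylcyclopentan-1-one (OH trans to the side chain)
Conditions: K2CO3 (cat.), MeOH, 0 °C
Reagents that add atoms: none
Why: Mild transesterification of the activated ester frees the alcohol without retro-aldol opening of the β-hydroxy ketone.

Step 7
Reactants: 10 (2R,3S)-2-[(3S)-3-(benzyloxy)-4-methylpent-4-en-1-yl]-3-hydroxy-2-methylcyclopentan-1-one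
Product: 12 (3S,5aR,8aS)-3-(benzyloxy)-2,2,5a-trimethyloctahydro-6H-cyclopenta[b]oxepin-6-one (trans-fused), via organomercurial 11 (not isolated)
Conditions: Hg(OCOCF3)2, CH2Cl2, −20 → 0 °C; then Bu3SnH, 0 → 25 °C
Reagents that add atoms: none
Why: Intramolecular alkoxymercuration–reductive demercuration (Markovnikov hydroalkoxylation) can only add the hydroxyl 7-exo at the tertiary alkene carbon, the CH2Hg carbon becomes the second methyl so no new stereocentre arises, and the fusion is trans because oxygen and chain were set trans in step 5.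

Step 8
Reactants: 12 (3S,5aR,8aS)-3-(benzyloxy)-2,2,5a-trimethyloctahydro-6H-cyclopenta[b]oxepin-6-one
Product: 13 (3S,5aR,6S,8aS)-3-(benzyloxy)-6-ethenyl-2,2,5a-trimethyloctahydro-2H-cyclopenta[b]oxepin-6-ol
Conditions: CH2=CHMgBr, CeCl3, THF, −78 °C
Reagents that add atoms: vinylmagnesium bromide C=C[Mg]Br
Why: Organocerium addition to the hindered, enolisable cyclopentanone occurs from the face opposite the angular methyl (as with 17-oxo steroids) and gives the tertiary allylic alcohol with OH cis to that methyl.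

Step 9
Reactants: 13 (3S,5aR,6S,8aS)-3-(benzyloxy)-6-ethenyl-2,2,5a-trimethyloctahydro-2H-cyclopenta[b]oxepin-6-ol
Product: 14 (3S,5aR,6R,8aS)-3-(benzyloxy)-2,2,5a-trimethyl-6-[(2S)-oxiran-2-yl]octahydro-2H-cyclopenta[b]oxepin-6-ol
Conditions: VO(acac)2 (5 mol %), t-BuOOH, CH2Cl2, 0 → 25 °C
Reagents that add atoms: tert-butyl hydroperoxide CC(C)(C)OO
Why: Vanadium-catalysed hydroxyl-directed epoxidation delivers oxygen syn to the carbinol through the erythro-type transition state with the bulky quaternary carbon anti to the forming C–O bond, which sets the oxirane carbon as (S).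

Step 10
Reactants: 14 (3S,5aR,6R,8aS)-3-(benzyloxy)-2,2,5a-trimethyl-6-[(2S)-oxiran-2-yl]octahydro-2H-cyclopenta[b]oxepin-6-ol
Product: 15 (3S,5aS,6R,9aS)-3-(benzyloxy)-6-(hydroxymethyl)-2,2,5a-trimethyloctahydro-1-benzoxepin-7(2H)-one
Conditions: BF3·OEt2 (0.5 equiv), CH2Cl2, −78 → −40 °C; NaHCO3 quench
Reagents that add atoms: none
Why: BF3 coordination opens the oxirane at the carbon next to the carbinol while the ring bond from the quaternary carbon to the carbinol carbon, anti-periplanar to the breaking C–O bond, shifts to that oxirane carbon and the carbinol becomes the C7 ketone (semipinacol rearrangement). The closest known reaction type is the Lewis-acid-promoted rearrangement of 2,3-epoxy alcohols to β-hydroxy ketones, including the ring enlargement of 1-oxiranylcycloalkanols to 2-(hydroxymethyl)cycloalkanones. No ring is closed by cyclisation: the cyclohexanone arises from the cyclopentane by insertion of the oxirane carbon between the quaternary carbon and the carbonyl carbon, a one-carbon enlargement that turns the trans-5,7 bicycle into the trans-6,7 bicycle of the target. The new stereocentre C6 is set by the configuration of the oxirane carbon because migration inverts it; this places the hydroxymethyl group cis to the angular methyl (equatorial), which is also the favoured epimer of this enolisable centre. The step needs migration of the quaternary ring carbon instead of the ring CH2, and both the higher migratory aptitude of the fully substituted carbon and the rotamer inherited from the directed epoxidation favour it. Low temperature and a non-nucleophilic counter-ion limit opening at the oxirane CH2 terminus.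

Step 11
Reactants: 15 (3S,5aS,6R,9aS)-3-(benzyloxy)-6-(hydroxymethyl)-2,2,5a-trimethyloctahydro-1-benzoxepin-7(2H)-one
Product: 16 (3S,5aS,6R,7R,9aS)-3-(benzyloxy)-6-(hydroxymethyl)-2,2,5a,7-tetramethyldecahydro-1-benzoxepin-7-ol
Conditions: MeLi, CeCl3, THF, −78 °C
Reagents that add atoms: methyllithium [Li]C
Why: Organocerium 1,2-addition (no enolisation or retro-aldol) comes from the equatorial direction because the axial path is blocked by the syn-axial C5a methyl, giving the axial tertiary alcohol (7R) of half A.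

Step 12
Reactants: 16 (3S,5aS,6R,7R,9aS)-3-(benzyloxy)-6-(hydroxymethyl)-2,2,5a,7-tetramethyldecahydro-1-benzoxepin-7-ol
Product: 17 (3S,5aS,6S,7R,9aS)-3-(benzyloxy)-6-(iodomethyl)-2,2,5a,7-tetramethyldecahydro-1-benzoxepin-7-ol
Conditions: I2, PPh3, imidazole, CH2Cl2, 0 → 25 °C
Reagents that add atoms: iodine II
Why: Appel iodination is selective for the primary hydroxyl over the hindered tertiary one and gives the radical precursor of half A.

Step 13
Reactants: 15 (3S,5aS,6R,9aS)-3-(benzyloxy)-6-(hydroxymethyl)-2,2,5a-trimethyloctahydro-1-benzoxepin-7(2H)-one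
Product: 18 (3S,5aS,6R,9aS)-3-hydroxy-6-(hydroxymethyl)-2,2,5a-trimethyloctahydro-1-benzoxepin-7(2H)-one
Conditions: H2 (1 atm), Pd/C, EtOAc, 25 °C
Reagents that add atoms: none
Why: Hydrogenolysis removes the benzyl ether from the material destined for half B, whose C3 oxygen is to be acetylated at the end.

Step 14
Reactants: 18 (3S,5aS,6R,9aS)-3-hydroxy-6-(hydroxymethyl)-2,2,5a-trimethyloctahydro-1-benzoxepin-7(2H)-one
Product: 20 (3S,5aS,9aS)-3-hydroxy-2,2,5a-trimethyl-6-methylideneoctahydro-1-benzoxepin-7(2H)-one, via mesylate 19 (not isolated)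
Conditions: MsCl, Et3N, CH2Cl2, −20 → 25 °C
Reagents that add atoms: none
Why: Selective mesylation of the primary hydroxyl followed by E1cB elimination with the amine gives the α-methylene ketone that serves as radical acceptor.

Step 15
Reactants: 17 (3S,5aS,6S,7R,9aS)-3-(benzyloxy)-6-(iodomethyl)-2,2,5a,7-tetramethyldecahydro-1-benzoxepin-7-ol; 20 (3S,5aS,9aS)-3-hydroxy-2,2,5a-trimethyl-6-methylideneoctahydro-1-benzoxepin-7(2H)-one
Product: 21 (3S,5aS,6S,9aS)-6-{2-[(3S,5aS,6S,7R,9aS)-3-(benzyloxy)-7-hydroxy-2,2,5a,7-tetramethyldecahydro-1-benzoxepin-6-yl]ethyl}-3-hydroxy-2,2,5a-trimethyloctahydro-1-benzoxepin-7(2H)-one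
Conditions: (Me3Si)3SiH, AIBN, toluene, 80 °C, slow addition of silane; 20 in slight excess
Reagents that add atoms: none
Why: In this Giese addition the primary radical from 17 adds to the unhindered CH2 terminus of the enone and the α-keto radical takes hydrogen from the silane on the face opposite the angular methyl, giving the equatorial side chain (6S), which is also the thermodynamic epimer; free hydroxyls are tolerated.

Step 16
Reactants: 21 (the coupled hydroxy ketone of step 15)
Product: 22 (3S,5aS,6R,9aS)-6-{2-[(3S,5aS,6S,7R,9aS)-3-(benzyloxy)-7-hydroxy-2,2,5a,7-tetramethyldecahydro-1-benzoxepin-6-yl]ethyl}-2,2,5a-trimethyl-7-methylidenedecahydro-1-benzoxepin-3-ol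
Conditions: Ph3PCH3Br, KOtBu, THF, 0 → 60 °C
Reagents that add atoms: methyltriphenylphosphonium bromide C[P+](c1ccccc1)(c1ccccc1)c1ccccc1.[Br-]
Why: Wittig methylenation of the α-branched cyclohexanone, with the two hydroxyls carried as alkoxides, installs the carbon that becomes the C7 methyl of half B.

Step 17
Reactants: 22 (the exocyclic alkene of step 16)
Product: 23 the 7-spiro-oxirane of 22 (new centre 7S; oxirane oxygen equatorial on the face opposite the C5a methyl, CH2 axial)
Conditions: mCPBA, NaHCO3, CH2Cl2, 0 °C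
Reagents that add atoms: 3-chloroperoxybenzoic acid OOC(=O)c1cccc(Cl)c1
Why: Peracid epoxidation of the exocyclic alkene occurs from the equatorial side because the axial side is shielded by the syn-axial C5a methyl, as in labdane 8(17)-enes.

Step 18
Reactants: 23 (the spiro-oxirane of step 17)
Product: 24 (3S,5aS,6S,7S,9aS)-6-{2-[(3S,5aS,6S,7R,9aS)-3-(benzyloxy)-7-hydroxy-2,2,5a,7-tetramethyldecahydro-1-benzoxepin-6-yl]ethyl}-2,2,5a,7-tetramethyldecahydro-1-benzoxepine-3,7-diol
Conditions: LiAlH4, THF, 0 → 25 °C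
Reagents that add atoms: none
Why: Hydride opens the spiro-oxirane at its CH2 carbon and leaves the equatorial tertiary alcohol with an axial methyl (7S) of half B.

Step 19
Reactants: 24 (the triol of step 18)
Product: 25 the 3,7-diacetate (half B) and 7-acetate (half A) of 24, with the benzyl ether on C3 of half A retained
Conditions: Ac2O, Sc(OTf)3 (5 mol %), MeCN, −20 → 0 °C
Reagents that add atoms: acetic anhydride CC(=O)OC(C)=O
Why: Sc(OTf)3-catalysed acylation esterifies hindered tertiary alcohols at low temperature without elimination, so the secondary and both tertiary hydroxyls are acetylated while the benzyl ether keeps the C3 oxygen of half A free of acetyl.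

Step 20
Reactants: 25 (the triacetate benzyl ether of step 19)
Product: 26 target, (3S,5aS,6S,7R,9aS)-6-{2-[(3S,5aS,6S,7S,9aS)-3,7-diacetoxy-2,2,5a,7-tetramethyldecahydro-1-benzoxepin-6-yl]ethyl}-3-hydroxy-2,2,5a,7-tetramethyldecahydro-1-benzoxepin-7-yl acetate
Conditions: H2 (1 atm), Pd/C, EtOAc, 25 °C
Reagents that add atoms: none
Why: Neutral hydrogenolysis of the benzyl ether leaves the three acetates, two of them tertiary, untouched and gives the target.

**Compound list**
1 | 2-methylcyclopentane-1,3-dione | CC1C(=O)CCC1=O | starting material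
2 | acrolein | C=CC=O | starting material
3 | 3-(1-methyl-2,5-dioxocyclopentyl)propanal | CC1(CCC=O)C(=O)CCC1=O | intermediate
4 | 2-bromopropene | CC(Br)=C | starting material
5 | 2-methyl-2-[(3S)-4-methyl-3-(trimethylsilyloxy)pent-4-en-1-yl]cyclopentane-1,3-dione | CC(=C)[C@@H](O[Si](C)(C)C)CCC1(C)C(=O)CCC1=O | intermediate
6 | 2-[(3S)-3-hydroxy-4-methylpent-4-en-1-yl]-2-methylcyclopentane-1,3-dione | CC(=C)[C@@H](O)CCC1(C)C(=O)CCC1=O | intermediate
7 | 2-[(3S)-3-(benzyloxy)-4-methylpent-4-en-1-yl]-2-methylcyclopentane-1,3-dione | CC(=C)[C@@H](OCc1ccccc1)CCC1(C)C(=O)CCC1=O | intermediate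
8 | (2R,3R)-2-[(3S)-3-(benzyloxy)-4-methylpent-4-en-1-yl]-3-hydroxy-2-methylcyclopentan-1-one | O=C1CC[C@@H](O)[C@@]1(C)CC[C@H](OCc1ccccc1)C(C)=C | intermediate
9 | (1S,2R)-2-[(3S)-3-(benzyloxy)-4-methylpent-4-en-1-yl]-2-methyl-3-oxocyclopentyl 4-nitrobenzoate | O=C1CC[C@H](OC(=O)c2ccc(cc2)[N+](=O)[O-])[C@@]1(C)CC[C@H](OCc1ccccc1)C(C)=C | intermediate
10 | (2R,3S)-2-[(3S)-3-(benzyloxy)-4-methylpent-4-en-1-yl]-3-hydroxy-2-methylcyclopentan-1-one | O=C1CC[C@H](O)[C@@]1(C)CC[C@H](OCc1ccccc1)C(C)=C | intermediate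
11 | {[(3S,5aR,8aS)-3-(benzyloxy)-2,5a-dimethyl-6-oxodecahydrocyclopenta[b]oxepin-2-yl]methyl}mercury trifluoroacetate (C2 epimers, both converge) | O=C1[C@]2(C)CC[C@H](OCc3ccccc3)C(C)(C[Hg]OC(=O)C(F)(F)F)O[C@H]2CC1 | intermediate
12 | (3S,5aR,8aS)-3-(benzyloxy)-2,2,5a-trimethyloctahydro-6H-cyclopenta[b]oxepin-6-one | O=C1[C@]2(C)CC[C@H](OCc3ccccc3)C(C)(C)O[C@H]2CC1 | intermediate
13 | (3S,5aR,6S,8aS)-3-(benzyloxy)-6-ethenyl-2,2,5a-trimethyloctahydro-2H-cyclopenta[b]oxepin-6-ol | C=C[C@]1(O)[C@]2(C)CC[C@H](OCc3ccccc3)C(C)(C)O[C@H]2CC1 | intermediate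
14 | (3S,5aR,6R,8aS)-3-(benzyloxy)-2,2,5a-trimethyl-6-[(2S)-oxiran-2-yl]octahydro-2H-cyclopenta[b]oxepin-6-ol | O[C@@]1([C@@H]2CO2)[C@]3(C)CC[C@H](OCc4ccccc4)C(C)(C)O[C@H]3CC1 | intermediate
15 | (3S,5aS,6R,9aS)-3-(benzyloxy)-6-(hydroxymethyl)-2,2,5a-trimethyloctahydro-1-benzoxepin-7(2H)-one | OC[C@H]1[C@]2(C)CC[C@H](OCc3ccccc3)C(C)(C)O[C@H]2CCC1=O | intermediate
16 | (3S,5aS,6R,7R,9aS)-3-(benzyloxy)-6-(hydroxymethyl)-2,2,5a,7-tetramethyldecahydro-1-benzoxepin-7-ol | OC[C@H]1[C@]2(C)CC[C@H](OCc3ccccc3)C(C)(C)O[C@H]2CC[C@@]1(C)O | intermediate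
17 | (3S,5aS,6S,7R,9aS)-3-(benzyloxy)-6-(iodomethyl)-2,2,5a,7-tetramethyldecahydro-1-benzoxepin-7-ol | IC[C@H]1[C@]2(C)CC[C@H](OCc3ccccc3)C(C)(C)O[C@H]2CC[C@@]1(C)O | intermediate
18 | (3S,5aS,6R,9aS)-3-hydroxy-6-(hydroxymethyl)-2,2,5a-trimethyloctahydro-1-benzoxepin-7(2H)-one | OC[C@H]1[C@]2(C)CC[C@H](O)C(C)(C)O[C@H]2CCC1=O | intermediate
19 | [(3S,5aS,6R,9aS)-3-hydroxy-2,2,5a-trimethyl-7-oxodecahydro-1-benzoxepin-6-yl]methyl methanesulfonate | CS(=O)(=O)OC[C@H]1[C@]2(C)CC[C@H](O)C(C)(C)O[C@H]2CCC1=O | intermediate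
20 | (3S,5aS,9aS)-3-hydroxy-2,2,5a-trimethyl-6-methylideneoctahydro-1-benzoxepin-7(2H)-one | C=C1[C@]2(C)CC[C@H](O)C(C)(C)O[C@H]2CCC1=O | intermediate
21 | (3S,5aS,6S,9aS)-6-{2-[(3S,5aS,6S,7R,9aS)-3-(benzyloxy)-7-hydroxy-2,2,5a,7-tetramethyldecahydro-1-benzoxepin-6-yl]ethyl}-3-hydroxy-2,2,5a-trimethyloctahydro-1-benzoxepin-7(2H)-one | O[C@H]1CC[C@]2(C)[C@H](CCC(=O)[C@H]2CC[C@H]2[C@]3(C)CC[C@H](OCc4ccccc4)C(C)(C)O[C@H]3CC[C@@]2(C)O)OC1(C)C | intermediate
22 | (3S,5aS,6R,9aS)-6-{2-[(3S,5aS,6S,7R,9aS)-3-(benzyloxy)-7-hydroxy-2,2,5a,7-tetramethyldecahydro-1-benzoxepin-6-yl]ethyl}-2,2,5a-trimethyl-7-methylidenedecahydro-1-benzoxepin-3-ol | O[C@H]1CC[C@]2(C)[C@H](CCC(=C)[C@H]2CC[C@H]2[C@]3(C)CC[C@H](OCc4ccccc4)C(C)(C)O[C@H]3CC[C@@]2(C)O)OC1(C)C | intermediate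
23 | 7-spiro-oxirane of 22 (half B: 3S,5aS,6S,7S,9aS; oxirane oxygen equatorial, CH2 axial; half A as in 21) | O[C@H]1CC[C@]2(C)[C@H](CC[C@@]3(CO3)[C@H]2CC[C@H]2[C@]4(C)CC[C@H](OCc5ccccc5)C(C)(C)O[C@H]4CC[C@@]2(C)O)OC1(C)C | intermediate
24 | (3S,5aS,6S,7S,9aS)-6-{2-[(3S,5aS,6S,7R,9aS)-3-(benzyloxy)-7-hydroxy-2,2,5a,7-tetramethyldecahydro-1-benzoxepin-6-yl]ethyl}-2,2,5a,7-tetramethyldecahydro-1-benzoxepine-3,7-diol | O[C@H]1CC[C@]2(C)[C@H](CC[C@](C)(O)[C@H]2CC[C@H]2[C@]3(C)CC[C@H](OCc4ccccc4)C(C)(C)O[C@H]3CC[C@@]2(C)O)OC1(C)C | intermediate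
25 | (3S,5aS,6S,7R,9aS)-3-(benzyloxy)-6-{2-[(3S,5aS,6S,7S,9aS)-3,7-diacetoxy-2,2,5a,7-tetramethyldecahydro-1-benzoxepin-6-yl]ethyl}-2,2,5a,7-tetramethyldecahydro-1-benzoxepin-7-yl acetate | CC(=O)O[C@H]1CC[C@]2(C)[C@H](CC[C@](C)(OC(C)=O)[C@H]2CC[C@H]2[C@]3(C)CC[C@H](OCc4ccccc4)C(C)(C)O[C@H]3CC[C@@]2(C)OC(C)=O)OC1(C)C | intermediate
26 | (3S,5aS,6S,7R,9aS)-6-{2-[(3S,5aS,6S,7S,9aS)-3,7-diacetoxy-2,2,5a,7-tetramethyldecahydro-1-benzoxepin-6-yl]ethyl}-3-hydroxy-2,2,5a,7-tetramethyldecahydro-1-benzoxepin-7-yl acetate | CC(=O)O[C@H]1CC[C@]2(C)[C@H](CC[C@](C)(OC(C)=O)[C@H]2CC[C@H]2[C@]3(C)CC[C@H](O)C(C)(C)O[C@H]3CC[C@@]2(C)OC(C)=O)OC1(C)C | target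

**Step count**
Total step count: 20. Longest linear sequence: 18 steps (steps 1–10, then 11–12 or 13–14, then 15–20).

**Steps most likely to fail**

Step 7. The seven-membered ring closure may be slower than intermolecular capture of the mercurinium ion by trifluoroacetate, or than mercuration of the benzyl arene. The fallback sets out from 10 and returns at 12. Epoxidation of the isopropenyl group with mCPBA gives the oxirane F1 (either epimer serves). Camphorsulfonic acid in CH2Cl2 opens it irreversibly, 7-exo at the tertiary carbon, to the 2-(hydroxymethyl)oxepane F2. 1,1'-Thiocarbonyldiimidazole converts the primary alcohol into the imidazolylthiocarbonate F3. Barton–McCombie reduction (Bu3SnH, AIBN, toluene, 110 °C) then turns the CH2O carbon into the second methyl and gives 12.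

Step 10. The ring CH2 may migrate instead of the quaternary carbon, or the complexed oxirane may be opened at its CH2 terminus. The fallback sets out from 13 and returns at 15. Dihydroxylation of the vinyl group (OsO4 cat., N-methylmorpholine N-oxide) gives the triol F4, shown as the (1S) epimer; the other epimer leads to the C6 epimer of 15, which is equilibrated. TBSCl/imidazole protects the primary hydroxyl to give the silyl ether F5, and MsCl/Et3N gives the secondary mesylate F6. Et2AlCl in CH2Cl2 at −78 °C forms the aluminium alkoxide of the tertiary alcohol and drives a concerted anti 1,2-shift with loss of mesylate (pinacol-type rearrangement of a β-mesyloxy alcohol) to the ring-enlarged silyloxymethyl ketone F7. HF·pyridine then gives 15.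

Step 5. Elimination to the β,γ-unsaturated ketone, or no substitution at all, may prevail at the carbinol next to the quaternary carbon. The fallback sets out from 7 and returns at 10, replacing steps 4–6. It is an enzymatic desymmetrising reduction (carbonyl reductase with NADPH recycling, or the whole-cell yeast reduction used for steroid seco-diones) of the kind known to give 3-hydroxy-2-alkyl-2-methylcyclopentanones with the hydroxyl cis to the methyl group. No inversion at carbon is then needed and no new compound is formed.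

**Further compounds**
F1 | step 7 | (2R,3S)-2-[(3S)-3-(benzyloxy)-3-(2-methyloxiran-2-yl)propyl]-3-hydroxy-2-methylcyclopentan-1-one (oxirane epimers) | O=C1CC[C@H](O)[C@@]1(C)CC[C@H](OCc1ccccc1)C1(C)CO1
F2 | step 7 | (3S,5aR,8aS)-3-(benzyloxy)-2-(hydroxymethyl)-2,5a-dimethyloctahydro-6H-cyclopenta[b]oxepin-6-one (C2 epimers) | O=C1[C@]2(C)CC[C@H](OCc3ccccc3)C(C)(CO)O[C@H]2CC1
F3 | step 7 | O-{[(3S,5aR,8aS)-3-(benzyloxy)-2,5a-dimethyl-6-oxodecahydrocyclopenta[b]oxepin-2-yl]methyl} 1H-imidazole-1-carbothioate | O=C1[C@]2(C)CC[C@H](OCc3ccccc3)C(C)(COC(=S)n3ccnc3)O[C@H]2CC1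
F4 | step 10 | (1S)-1-[(3S,5aR,6R,8aS)-3-(benzyloxy)-6-hydroxy-2,2,5a-trimethyloctahydro-2H-cyclopenta[b]oxepin-6-yl]ethane-1,2-diol | O[C@@]1([C@@H](O)CO)[C@]2(C)CC[C@H](OCc3ccccc3)C(C)(C)O[C@H]2CC1
F5 | step 10 | (1S)-1-[(3S,5aR,6R,8aS)-3-(benzyloxy)-6-hydroxy-2,2,5a-trimethyloctahydro-2H-cyclopenta[b]oxepin-6-yl]-2-[(tert-butyldimethylsilyl)oxy]ethan-1-ol | O[C@@]1([C@@H](O)CO[Si](C)(C)C(C)(C)C)[C@]2(C)CC[C@H](OCc3ccccc3)C(C)(C)O[C@H]2CC1
F6 | step 10 | (1S)-1-[(3S,5aR,6R,8aS)-3-(benzyloxy)-6-hydroxy-2,2,5a-trimethyloctahydro-2H-cyclopenta[b]oxepin-6-yl]-2-[(tert-butyldimethylsilyl)oxy]ethyl methanesulfonate | O[C@@]1([C@@H](OS(C)(=O)=O)CO[Si](C)(C)C(C)(C)C)[C@]2(C)CC[C@H](OCc3ccccc3)C(C)(C)O[C@H]2CC1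
F7 | step 10 | (3S,5aS,6R,9aS)-3-(benzyloxy)-6-{[(tert-butyldimethylsilyl)oxy]methyl}-2,2,5a-trimethyloctahydro-1-benzoxepin-7(2H)-one | CC(C)(C)[Si](C)(C)OC[C@H]1[C@]2(C)CC[C@H](OCc3ccccc3)C(C)(C)O[C@H]2CCC1=O
F0 | step 5 | none | none
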